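The sum c(L) + c(D.L) stays at the charge of L, and the step to D.L has no way back.

    D + L → L + J (k1 = 71 M⁻¹ h⁻¹)
    Q + L + J → L + E (k2 = 970 M⁻² h⁻¹)
    D + Q → D.Q (k3 = 0.088 M⁻¹ h⁻¹)
    D + L → D.L (k4 = 0.037 M⁻¹ h⁻¹)

D 0.90 M; Q 0.800 equiv; L 0.05 mol%

* the form that holds most of the catalyst when 10% of the D are converted (L / D.L)
* its share of the catalyst then
* apparent order in Q when 10% of the D are converted (percent change of the rate of making E for one percent more Q charged)
* factor on the rate of making E when 10% of the D are converted if L is charged twice over

My reckoning follows how far the L has decayed by the moment of looking, when 10% of the D is converted. With c(D) held at its charge, L falls by a pseudo-first-order decay with a lifetime of 30.0 h. So I count lifetimes: the lifetime count is the time to the look divided by this lifetime, and L keeps exp(−count) of its charge. D.L is an off-cycle form, outside the working round.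

1. I start with the main step alone, c(L) held at its charge. D then decays at 0.0319 h⁻¹, so the look comes after 3.30 h. That is 0.110 lifetimes, and L keeps 89.6%.

2. I add D + Q → D.Q, with c(Q) held at its charge. It takes D at 0.0634 h⁻¹, twice the main step. The look moves up to 1.11 h, and the count drops to 0.0368.

3. I add the rest. Q + L + J → L + E takes neither D nor L net, so the count stays. The step to D.L draws on D at 1.67 × 10⁻⁵ h⁻¹, far less than the main step, so the clock stays as well.

My reckoning gives L as the main form, with a share of 96.4%. It goes no further, and I commit to no number for the order or the factor.

The forecast says L, with a share of 96.5% (95.5% to 97.5%). It gives an order in Q of 0.37 (0.25 to 0.5) and, on the ground that "more L raises both the catalyst and J", a factor of 2.8 (2.6 to 3).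

The flask gives L at 96.4%, an order in Q of 0.36 and a factor of 2.82. It reaches the look at 1.15 h, against my 1.11 h. To use the count once more, I take the flask at 15.0 h, where 38% of the D is left, and run the lifetime on the mean of the charge and that remainder. This gives 0.345 lifetimes, so L should keep 70.8%. The flask then holds L at 74.0%.

All constants were set for the occasion; the result is computed.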